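Ring labels: A is the ring whose C1 carries the D–A bridge, with O at C3, C4 and C5 (C5–O–ring B). B is the para-phenylene. C is the ring with O–ring D at C2 and O at C3 and C4. D is the ortho-phenylene.
Cuts, in retrosynthetic order: four O–H back to O–Me; the ring D benzylic CH2 back to C=O and then C=CH2; ring A C1–CH2 (retro para-Claisen, chain returned to the C4 oxygen); the methylene back to a ketone; C4 O–CH2; the C–D aryl ether; the B–C CH2–CH2 bridge; the A–B aryl ether.
Enabling feature: ring A C1 lies para to the C4 oxygen. Both carbons ortho to that oxygen are blocked, C3 by OMe and C5 by O–ring B, so an allyl group leaving O4 can settle only at C1.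
Forward order: A–B ether (SNAr), B–C bridge (Wittig, H2), C–D ether (SNAr), closure of the single 17-membered ring at O4 by phenacyl alkylation, methylenation, thermal walk of the ring from O4 to C1, excision of the extra carbon, demethylation.
Stereochemistry: the target has no stereocentre and no fixed double bond. The sp3 centres that appear in passing are erased in the same or the next step.

Key step: step 14

Assumption: the target SMILES carries no stereodescriptor, so the macrocycle is treated as achiral and conformationally mobile. Stilbene 12 is carried as an E/Z mixture.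

Step 1
Reactants: 1 o-vanillin (2-hydroxy-3-methoxybenzaldehyde)
Product: 2 3-methoxy-2-(methoxymethoxy)benzaldehyde
Conditions: MOMCl, K2CO3, acetone, 0 °C → rt
Reagents that add atoms: chloromethyl methyl ether, COCCl
Why: Williamson-type O-alkylation with the very reactive chloromethyl ether masks the future ring A C4 oxygen as an acetal that tolerates base, hydride, hydrogenation and enolate chemistry yet leaves under mild acid.

Step 2
Reactants: 2 3-methoxy-2-(methoxymethoxy)benzaldehyde
Product: 4 3-methoxy-2-(methoxymethoxy)phenol, via aryl formate 3 (not isolated)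
Conditions: mCPBA, CH2Cl2, 0 °C → rt; NaHCO3 wash; crude 3, K2CO3 (cat.), MeOH, rt
Reagents that add atoms: 3-chloroperbenzoic acid, OOC(=O)c1cccc(Cl)c1
Why: Baeyer–Villiger oxidation of an electron-rich benzaldehyde proceeds with aryl migration, and base-catalysed methanolysis of the formate unveils the ring A C5 phenol at the position fixed by the old aldehyde, so no selective reaction of a catechol is needed.

Step 3
Reactants: 4 3-methoxy-2-(methoxymethoxy)phenol; 5 4-fluorobenzaldehyde
Product: 6 4-[3-methoxy-2-(methoxymethoxy)phenoxy]benzaldehyde (A–B aldehyde)
Conditions: K2CO3, DMF, 110 °C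
Reagents that add atoms: none
Why: Nucleophilic aromatic substitution (addition–elimination) on a fluoride activated by a para formyl group is a standard diaryl ether synthesis, and the non-enolisable aldehyde survives carbonate.

Step 4
Reactants: 7 2-hydroxy-3,4-dimethoxybenzaldehyde
Product: 8 2-(benzyloxy)-3,4-dimethoxybenzaldehyde
Conditions: BnBr, K2CO3, DMF, rt
Reagents that add atoms: benzyl bromide, BrCc1ccccc1
Why: Williamson benzylation gives an ether that withstands hydride, mild acid and ylide and that will leave during the later hydrogenation without an extra step.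

Step 5
Reactants: 8 2-(benzyloxy)-3,4-dimethoxybenzaldehyde
Product: 9 [2-(benzyloxy)-3,4-dimethoxyphenyl]methanol
Conditions: NaBH4, MeOH, 0 °C
Reagents that add atoms: none
Why: Borohydride reduction of an aromatic aldehyde to the benzylic alcohol is chemoselective and leaves the ethers untouched.

Step 6
Reactants: 9 [2-(benzyloxy)-3,4-dimethoxyphenyl]methanol
Product: 10 [2-(benzyloxy)-3,4-dimethoxybenzyl]triphenylphosphonium bromide
Conditions: PPh3·HBr, MeCN, reflux
Reagents that add atoms: triphenylphosphine hydrobromide, Br.c1ccc(cc1)P(c1ccccc1)c1ccccc1
Why: The electron-rich benzylic alcohol ionises under the mild acidity of PPh3·HBr and is trapped by the phosphine, the standard one-step preparation of benzylic phosphonium salts, with the benzyl ether left intact.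

Step 7
Reactants: 10 [2-(benzyloxy)-3,4-dimethoxybenzyl]triphenylphosphonium bromide; 6 A–B aldehyde
Product: 12 A–B–C stilbene (E/Z mixture; ring A OMOM and ring C OBn), via phosphorus ylide 11 (not isolated)
Conditions: KOtBu, THF, 0 °C; then 6, 0 °C → rt
Reagents that add atoms: none
Why: Wittig olefination of an aromatic aldehyde with a semi-stabilised benzylic ylide is reliable, and its lack of E/Z control does not matter because the double bond is hydrogenated next.

Step 8
Reactants: 12 A–B–C stilbene
Product: 13 A–B–C bibenzyl phenol (2,3-dimethoxy-6-(2-{4-[3-methoxy-2-(methoxymethoxy)phenoxy]phenyl}ethyl)phenol)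
Conditions: H2 (1 atm), Pd/C (10 wt%), EtOAc–EtOH, rt
Reagents that add atoms: none
Why: Heterogeneous catalytic hydrogenation saturates both stilbene isomers to the same bibenzyl and hydrogenolyses the benzyl ether in the same operation, freeing only the ring C phenol because the MOM acetal is inert to H2 over Pd/C.

Step 9
Reactants: 13 A–B–C bibenzyl phenol; 14 2'-fluoroacetophenone
Product: 15 open-chain A–B–C–D methyl ketone (1-{2-[2,3-dimethoxy-6-(2-{4-[3-methoxy-2-(methoxymethoxy)phenoxy]phenyl}ethyl)phenoxy]phenyl}ethanone)
Conditions: K2CO3, DMF, 140 °C (14 in excess, concentrated)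
Reagents that add atoms: none
Why: Nucleophilic aromatic substitution on a fluoride activated by the ortho acetyl group forms the C–D diaryl ether at a stage where no aldehyde is left to condense with the methyl ketone.

Step 10
Reactants: 15 open-chain A–B–C–D methyl ketone
Product: 17 open-chain bromomethyl ketone (ring D–C(=O)–CH2Br; ring A OMOM), via silyl enol ether 16 (not isolated)
Conditions: LiN(SiMe3)2, Me3SiCl (internal quench), THF, −78 °C; crude 16, NBS, THF, 0 °C
Reagents that add atoms: N-bromosuccinimide, O=C1CCC(=O)N1Br; chlorotrimethylsilane (its atoms stay only in 16), C[Si](C)(C)Cl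
Why: Kinetic deprotonation of the only enolisable position and O-silylation give a silyl enol ether far more nucleophilic towards NBS than any alkoxyarene ring, so this two-stage ketone α-bromination places bromine on the acetyl carbon only.

Step 11
Reactants: 17 open-chain bromomethyl ketone
Product: 18 bromo keto phenol (17 with the ring A C4 oxygen free)
Conditions: TsOH·H2O (cat.), MeOH–CH2Cl2, 40 °C
Reagents that add atoms: none
Why: Acid-catalysed acetal exchange with methanol removes the MOM group and traps its formaldehyde unit as a dialkyl acetal, away from the free para position C1, while aryl ethers and the bromo ketone are inert to dilute acid.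

Step 12
Reactants: 18 bromo keto phenol
Product: 19 macrocyclic keto ether (17-membered; ring A C4–O–CH2–C(=O)–ring D)
Conditions: Cs2CO3, MeCN, 50 °C, slow addition of 18 (final 2 mM)
Reagents that add atoms: none
Why: Intramolecular Williamson etherification (exo-tet closure) pairs the caesium phenoxide with an exceptionally SN2-reactive phenacyl bromide, so ring closure stays fast at the low stationary concentration that suppresses oligomers.

Step 13
Reactants: 19 macrocyclic keto ether
Product: 20 macrocyclic 2-(ring D)allyl ether of the ring A C4 oxygen (17-membered; exocyclic C=CH2)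
Conditions: MePPh3Br, KOtBu, THF, 0 °C → rt
Reagents that add atoms: methyltriphenylphosphonium bromide, C[P+](c1ccccc1)(c1ccccc1)c1ccccc1.[Br-]
Why: Wittig methylenation with the non-stabilised ylide converts aryl ketones, α-aryloxy ones included, into 1,1-disubstituted alkenes and touches nothing else in 19.

Step 14
Reactants: 20 macrocyclic 2-(ring D)allyl ether
Product: 23 macrocyclic C1-allylated phenol (17-membered; ring A C1–CH2–C(=CH2)–ring D; free C4–OH), via ortho-dienone 21 (not isolated), via para-dienone 22 (not isolated)
Conditions: PhNEt2 (0.01 M), BHT (cat.), 200 °C, sealed tube, Ar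
Reagents that add atoms: none
Why: Proposed new method: heat should first drive an aromatic Claisen [3,3] shift that bonds the exocyclic methylene carbon to the methoxy-bearing C3 of ring A (the route through the aryloxy-bearing C5 is open too but pinches the ring to 15 members), and because the resulting cyclohexa-2,4-dienone 21 has no hydrogen on its new quaternary carbon it can only revert or undergo a Cope [3,3] shift that passes the former O–CH2 carbon to C1, after which cross-conjugated dienone 22 tautomerises to phenol 23. The closest known reaction type is the para-Claisen rearrangement of acyclic allyl and methallyl 2,6-dialkoxyphenyl ethers in hot dialkylanilines; new here is that the migrating allyl unit is a link of a macrocycle, which should be tolerated because each shift only asks the three allyl carbons to lie over one face of ring A and the twelve-atom B–C–D tether between C5 and the central allyl carbon is long and hinged at two ether oxygens and one CH2–CH2 unit. The 17-membered ring of 23 is closed at the C1–CH2 bond by a transannular pericyclic closure through a six-membered chair- or boat-like array in which the C3–CH2 bond breaks as the new one forms, so the large ring is never opened and keeps 17 members in 20, 21, 22 and 23. The sp3 carbons C3 of 21 and C1 of 22 are transient, racemic and erased by the Cope shift and the tautomerisation, so no stereocentre has to be controlled. The selectivity required is delivery to C1 alone, and the substrate secures it because C3 and C5 both carry oxygen substituents while C1 is the only terminus with a hydrogen to lose, so both ortho pathways drain into the same product. The ring D aryl group on the central allyl carbon stabilises the diyl-like character of both transition states, and the basic solvent and radical inhibitor hold back ionisation of the ether and polymerisation of the styrene unit.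

Step 15
Reactants: 23 macrocyclic C1-allylated phenol
Product: 24 macrocyclic tetramethyl ether with exocyclic methylene
Conditions: MeI, K2CO3, acetone, reflux
Reagents that add atoms: iodomethane, CI
Why: Williamson methylation caps the liberated C4 phenol with the same group as the other three oxygens, so it resists periodate and falls in the final global demethylation.

Step 16
Reactants: 24 macrocyclic tetramethyl ether with exocyclic methylene
Product: 26 macrocyclic deoxybenzoin ketone (ring D–C(=O)–CH2–ring A C1), via vicinal diol 25 (not isolated)
Conditions: OsO4 (cat.), NaIO4, 2,6-lutidine, dioxane–H2O, rt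
Reagents that add atoms: osmium tetroxide (delivers the diol oxygens, one of which stays as the carbonyl oxygen), O=[Os](=O)(=O)=O; sodium periodate (terminal oxidant that restores OsO4), [Na+].[O-]I(=O)(=O)=O
Why: Lemieux–Johnson oxidation osmylates the only alkene and cleaves the diol in the same flask to the aryl ketone, the prior methylation keeping periodate from oxidising ring A to a quinone.

Step 17
Reactants: 26 macrocyclic deoxybenzoin ketone
Product: 28 tetra-O-methyl ether of the target, via benzylic alcohol 27 (not isolated)
Conditions: Et3SiH, CF3CO2H, CH2Cl2, 0 °C → rt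
Reagents that add atoms: none
Why: Ionic hydrogenation (Kursanov–Parnes reduction) gives alcohol 27 by protonation and hydride transfer, and 27 ionises readily to an ortho-aryloxy-stabilised benzylic cation that takes a second hydride, while both ring C positions ortho to the diaryl ether oxygen are substituted so no xanthene-type cyclisation can intervene.

Step 18
Reactants: 28 tetra-O-methyl ether of the target
Product: 29 CNP0114693.0 (target)
Conditions: BBr3, CH2Cl2, −78 °C → rt; then H2O
Reagents that add atoms: none
Why: Lewis-acid demethylation with BBr3 cleaves the four O–CH3 bonds by bromide attack on methyl, whereas the two diaryl ether linkages offer no sp3 carbon and stay intact.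

Compound list
1 | o-vanillin (2-hydroxy-3-methoxybenzaldehyde) | COc1cccc(C=O)c1O | starting material
2 | 3-methoxy-2-(methoxymethoxy)benzaldehyde | COCOc1c(OC)cccc1C=O | intermediate
3 | 3-methoxy-2-(methoxymethoxy)phenyl formate (not isolated) | COCOc1c(OC)cccc1OC=O | intermediate
4 | 3-methoxy-2-(methoxymethoxy)phenol | COCOc1c(OC)cccc1O | intermediate
5 | 4-fluorobenzaldehyde | O=Cc1ccc(F)cc1 | starting material
6 | 4-[3-methoxy-2-(methoxymethoxy)phenoxy]benzaldehyde | COCOc1c(OC)cccc1Oc1ccc(C=O)cc1 | intermediate
7 | 2-hydroxy-3,4-dimethoxybenzaldehyde | COc1ccc(C=O)c(O)c1OC | starting material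
8 | 2-(benzyloxy)-3,4-dimethoxybenzaldehyde | COc1ccc(C=O)c(OCc2ccccc2)c1OC | intermediate
9 | [2-(benzyloxy)-3,4-dimethoxyphenyl]methanol | COc1ccc(CO)c(OCc2ccccc2)c1OC | intermediate
10 | [2-(benzyloxy)-3,4-dimethoxybenzyl]triphenylphosphonium bromide | COc1ccc(C[P+](c2ccccc2)(c2ccccc2)c2ccccc2)c(OCc2ccccc2)c1OC.[Br-] | intermediate
11 | [2-(benzyloxy)-3,4-dimethoxybenzylidene]triphenylphosphorane (not isolated) | COc1ccc(C=P(c2ccccc2)(c2ccccc2)c2ccccc2)c(OCc2ccccc2)c1OC | intermediate
12 | A–B–C stilbene, E/Z mixture (double-bond geometry left open on purpose) | COCOc1c(OC)cccc1Oc1ccc(C=Cc2ccc(OC)c(OC)c2OCc2ccccc2)cc1 | intermediate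
13 | A–B–C bibenzyl phenol | COCOc1c(OC)cccc1Oc1ccc(CCc2ccc(OC)c(OC)c2O)cc1 | intermediate
14 | 2'-fluoroacetophenone | CC(=O)c1ccccc1F | starting material
15 | open-chain A–B–C–D methyl ketone | CC(=O)c1ccccc1Oc1c(OC)c(OC)ccc1CCc1ccc(cc1)Oc1cccc(OC)c1OCOC | intermediate
16 | trimethylsilyl enol ether of 15 (not isolated) | C=C(O[Si](C)(C)C)c1ccccc1Oc1c(OC)c(OC)ccc1CCc1ccc(cc1)Oc1cccc(OC)c1OCOC | intermediate
17 | open-chain bromomethyl ketone | BrCC(=O)c1ccccc1Oc1c(OC)c(OC)ccc1CCc1ccc(cc1)Oc1cccc(OC)c1OCOC | intermediate
18 | bromo keto phenol | BrCC(=O)c1ccccc1Oc1c(OC)c(OC)ccc1CCc1ccc(cc1)Oc1cccc(OC)c1O | intermediate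
19 | macrocyclic keto ether (17-membered) | COc1cccc2c1OCC(=O)c1ccccc1Oc1c(OC)c(OC)ccc1CCc1ccc(O2)cc1 | intermediate
20 | macrocyclic 2-(ring D)allyl ether of ring A O4 (17-membered) | COc1cccc2c1OCC(=C)c1ccccc1Oc1c(OC)c(OC)ccc1CCc1ccc(O2)cc1 | intermediate
21 | ortho-dienone, allyl terminus on C3 (racemic, not isolated) | COC12C=CC=C(C1=O)Oc1ccc(cc1)CCc1ccc(OC)c(OC)c1Oc1ccccc1C(=C)C2 | intermediate
22 | para-dienone, allyl terminus on C1 (racemic, not isolated) | COC1=CC2C=C(C1=O)Oc1ccc(cc1)CCc1ccc(OC)c(OC)c1Oc1ccccc1C(=C)C2 | intermediate
23 | macrocyclic C1-allylated phenol (17-membered) | COc1cc2cc(c1O)Oc1ccc(cc1)CCc1ccc(OC)c(OC)c1Oc1ccccc1C(=C)C2 | intermediate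
24 | macrocyclic tetramethyl ether with exocyclic methylene | COc1cc2cc(c1OC)Oc1ccc(cc1)CCc1ccc(OC)c(OC)c1Oc1ccccc1C(=C)C2 | intermediate
25 | vicinal diol from 24 (racemic, not isolated) | COc1cc2cc(c1OC)Oc1ccc(cc1)CCc1ccc(OC)c(OC)c1Oc1ccccc1C(O)(CO)C2 | intermediate
26 | macrocyclic deoxybenzoin ketone | COc1cc2cc(c1OC)Oc1ccc(cc1)CCc1ccc(OC)c(OC)c1Oc1ccccc1C(=O)C2 | intermediate
27 | benzylic alcohol from 26 (racemic, not isolated) | COc1cc2cc(c1OC)Oc1ccc(cc1)CCc1ccc(OC)c(OC)c1Oc1ccccc1C(O)C2 | intermediate
28 | tetra-O-methyl ether of the target | COc1cc2cc(c1OC)Oc1ccc(cc1)CCc1ccc(OC)c(OC)c1Oc1ccccc1CC2 | intermediate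
29 | CNP0114693.0 | Oc1cc2cc(c1O)Oc1ccc(cc1)CCc1ccc(O)c(O)c1Oc1ccccc1CC2 | target

Total step count: 18.
Longest linear sequence: 15 steps (steps 1–3 and 7–18 from 1; the branch from 7 through steps 4–6 is equally long).

Steps most likely to fail

1. Step 14.
- What may go wrong: the tether may keep the allyl unit from stacking over ring A. The first shift would then not start below the temperature at which the O–CH2 bond homolyses. Dienone 21 may also be drained by an internal Diels–Alder addition before the Cope shift.
- Fallback (known chemistry, from 15 back to 26): the C1–CH2 bond is made by cross-coupling instead of rearrangement. Acid-catalysed methanolysis (TsOH·H2O, MeOH) removes the MOM group and gives the open-chain keto phenol F1. NBS in CH2Cl2 at low temperature brominates the only free position para to the phenol and gives the C1-bromo keto phenol F2. MeI and K2CO3 give the C1-bromo keto methyl ether F3. A palladium-catalysed ketone α-arylation (Pd2(dba)3, Xantphos, NaOtBu, toluene, 90 °C, slow addition) then joins the acetyl CH3 to ring A C1 and delivers 26 directly.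

2. Step 12.
- What may go wrong: intermolecular alkylation leading to oligomers may outrun ring closure if the open chain prefers extended conformations.
- Fallback (from 12 back to 19): the large ring is closed at a different bond, the C–D aryl ether. Methanolysis of the MOM group (TsOH·H2O, MeOH–THF) gives the stilbene phenol F4. Alkylation with commercial 2-bromo-2'-fluoroacetophenone (K2CO3, acetone, rt) gives the stilbene 2-fluorophenacyl ether F5. Hydrogenation (H2, 1 atm, Pd/C, EtOAc, stopped after the calculated uptake) saturates the bridge, removes the benzyl group and gives the bibenzyl fluoro keto phenol F6. An intramolecular nucleophilic aromatic substitution on the ketone-activated fluoride (Cs2CO3, DMF, 110 °C, slow addition) gives 19.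

3. Step 9.
- What may go wrong: addition–elimination may be slow at a phenoxide flanked on both sides. Base-induced self-condensation of the methyl ketone then takes over during the long heating.
- Fallback (from 13 straight to 15): the diaryl ether is made by copper catalysis instead of SNAr. This is an Ullmann-type coupling of 13 with 2'-bromoacetophenone (CuI, picolinic acid, K3PO4, DMSO, 90 °C), a ligand system suited to hindered phenols. No new intermediate is formed.

Further compounds
F1 | step 14 | open-chain keto phenol (15 without MOM) | CC(=O)c1ccccc1Oc1c(OC)c(OC)ccc1CCc1ccc(cc1)Oc1cccc(OC)c1O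
F2 | step 14 | C1-bromo keto phenol | CC(=O)c1ccccc1Oc1c(OC)c(OC)ccc1CCc1ccc(cc1)Oc1cc(Br)cc(OC)c1O
F3 | step 14 | C1-bromo keto methyl ether | CC(=O)c1ccccc1Oc1c(OC)c(OC)ccc1CCc1ccc(cc1)Oc1cc(Br)cc(OC)c1OC
F4 | step 12 | stilbene phenol (12 without MOM, E/Z mixture) | COc1cccc(Oc2ccc(C=Cc3ccc(OC)c(OC)c3OCc3ccccc3)cc2)c1O
F5 | step 12 | stilbene 2-fluorophenacyl ether (E/Z mixture) | COc1cccc(Oc2ccc(C=Cc3ccc(OC)c(OC)c3OCc3ccccc3)cc2)c1OCC(=O)c1ccccc1F
F6 | step 12 | bibenzyl fluoro keto phenol | COc1cccc(Oc2ccc(CCc3ccc(OC)c(OC)c3O)cc2)c1OCC(=O)c1ccccc1F
F0 | step 9 | none | none
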